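Readings and results were computed for an exercise; scatter was added.

Wednesday's flask, the run nearest to alder, reaches 53.0% target at 30.0 min, and you want to know where such a flask stands at 80 min.

| flask | solid electrophile | nucleophile | remark | time |
|---|---|---|---|---|
| Wednesday's | 0.034 M | 1.2 equiv | run made earlier |  |
| Tuesday's | 0.10 M | 1.2 equiv | run made earlier |  |
| cedar | 0.050 M | 1.80 equiv |  | 80 min |
| alder | 0.050 M | 1.20 equiv |  | 80 min |
| elm | 0.050 M | 2.70 equiv |  | 80 min |

| run | time / min | solid electrophile / % | target / % |
|---|---|---|---|
| Wednesday's | 2.50 | 0.3 | 15.5 |
| Wednesday's | 8.00 | 0.7 | 29.1 |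
| Wednesday's | 12.0 | 0.5 | 35.2 |
| Wednesday's | 20.0 | 0 | 44.1 |
| Wednesday's | 30.0 | 0.6 | 53.0 |
| Tuesday's | 2.50 | 48.6 | 16.0 |
| Tuesday's | 4.00 | 39.7 | 24.1 |
| Tuesday's | 8.00 | 25.3 | 33.1 |
| Tuesday's | 15.0 | 14.6 | 45.5 |
| Tuesday's | 30.0 | 0 | 64.0 |

(each reading ± 1 percentage point)

- the numbers in the tables scatter by 1 percentage point (one standard deviation)
- at the start none of the solid electrophile is in solution
- what has only dissolved of solid electrophile counts as not reacted

- part of the solid electrophile that has reacted (what has only dissolved counts as not reacted) at the end, cedar
- part of the solid electrophile that has reacted (what has only dissolved counts as not reacted) at the end, alder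
- part of the solid electrophile that has reacted (what has only dissolved counts as not reacted) at the end, elm
- what raising the equivalents of nucleophile from its lowest to its highest value here does to the part of the solid electrophile that has reacted (what has only dissolved counts as not reacted) (changes below 5 percentage points count as none) (it rises / no change / it falls)

Read the runs as a ladder, fastest rung first.

1. Dissolving. Wednesday's first reading shows 0.3% solid, with a scatter of 1 percentage point. In Tuesday's flask at 8.00 min, solid and target leave 0.0416 M dissolved, a reading of the ceiling. Alder's 0.050 M stands above it by 16.8% of its charge, and Wednesday's flask turns 15.5% into target by 2.50 min, so I treat alder as dissolved after the first minutes.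

2. The burst. Wednesday's target reaches 15.5% in 2.50 min, but gains 8.9 points over the last 10.0 min. Per minute that is a fall of 6.97 times, while the unreacted part fell 2.13 times. So free nucleophile must have dropped early.

3. The tail. From 8.00 min to 30.0 min Wednesday's unreacted part falls at 0.0187 /min. This is the tail constant, the fraction of what is unreacted that reacts per minute once free nucleophile is frozen (pseudo-first-order). Its half-life is 37.1 min. Check it: at 20.0 min it gives 56.7% unreacted, and the reading is 55.9%.

4. Alder. Let Wednesday's flask, with the same equivalents but 0.034 M against alder's 0.050 M, stand in and run 50.0 min longer. My reckoning for alder gives 81.5% reacted. Cedar and elm carry more nucleophile, so I expect them higher.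

The forecast gives 65% for alder, 88% for cedar and 99% for elm, and says it rises, holding that alder's charge “caps conversion near 60–67%”. My figure stands above its alder value, because my tail has no ceiling.

The flask gives 83.2% for alder, 95.9% for cedar and 99.7% for elm; the part reacted: it rises, by 17 points.

    electrophile + nucleophile → acid set free + target (k = 0.0420 /M/s)
    nucleophile + acid set free ⇌ protonated nucleophile, settled at all times (K = 9100 /M)
    acid set free → by-product carried off (k = 0.100 /s)
    nucleophile ⇌ dormant form (K = 1.60, k = 0.00220 /s)
    solid electrophile ⇌ electrophile, rate k5*(cs5 - [electrophile]) while solid is left; crystals form when [electrophile] > cs5 (solubility = 42.0 mM, k = 0.0250 /s)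

Alder's free nucleophile stands at 12.7% of its charge at 40.0 min and 10.3% at 80.0 min. Over those 40.0 min its electrophile goes from 33.5% to 16.8%, half, against the tail half-life of 37.1 min read from Wednesday's flask. The neighbour of alder with 0.013 M solid electrophile ends with 19% of its nucleophile free, 0.479 of alder's free concentration at the end. Wednesday's tail constant, taken for alder's, scaled by that ratio and run from the start, leaves 48.8% unreacted over 80 min, and that neighbour holds 43.1% electrophile.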